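**Strategy.** The route rests on disconnecting C7–C8, the bond between the lactone-bearing ring-fusion carbon and the acyloxy carbinol. A preformed, enantioenriched 5-alkenyl-3-(bromomethyl)butenolide carrying a C8 aldehyde is closed by chromium(II): the allyl unit C13–C11=C7 hidden in the butenolide attacks C8 through C7. One operation thus closes the ten-membered carbocycle (C1–C10) onto the existing γ-lactone, sets C7 and C8 by relay from C6 (the only reagent-set stereocentre), and unveils the C11=C13 exo-methylene. The key step exploits that C7, shared by both rings, is the γ-terminus of a 2-carboxyallyl unit and C8 a carbinol. The C8 carbinol is then inverted while the isovalerate is installed.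

Key step: step 15

Remark: germacranolide numbering is used throughout (carbocycle C1–C10, lactone O–C6–C7–C11–C12, exo-methylene C13, C14 on C10, C15 on C4). Both ring olefins have their two ring carbons cis; they are E by CIP only because of the CH2O substituents.

**Step 1**
Reactants: 1 triethyl phosphonoacetate; 2 2-bromo-1,1-dimethoxyethane
Product: 3 ethyl 2-(diethoxyphosphoryl)-4,4-dimethoxybutanoate (racemic)
Conditions: NaH, DMSO, rt; then 2, NaI (cat.), 80 °C
Reagents that add atoms: none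
Why: SN2 C-alkylation of the sodium phosphonoacetate (malonate-type alkylation) joins C10 to the C9–C8 acetal unit; the stereocentre formed is destroyed in step 2.

**Step 2**
Reactants: 3 ethyl 2-(diethoxyphosphoryl)-4,4-dimethoxybutanoate; 4 acrolein
Product: 5 ethyl (E)-2-(2,2-dimethoxyethyl)penta-2,4-dienoate
Conditions: NaH, THF, 0 °C; then 4, −78 → 0 °C
Reagents that add atoms: none
Why: Horner–Wadsworth–Emmons olefination, whose thermodynamically preferred E-enoate (ester trans to the vinyl group) is the C1=C10 geometry with C2 and C9 cis; any minor Z isomer is removed by chromatography.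

**Step 3**
Reactants: 5 ethyl (E)-2-(2,2-dimethoxyethyl)penta-2,4-dienoate
Product: 6 (E)-2-(2,2-dimethoxyethyl)penta-2,4-dien-1-ol
Conditions: DIBAL-H, CH2Cl2, −78 °C; Rochelle salt work-up
Reagents that add atoms: none
Why: 1,2-Reduction of the conjugated ester by DIBAL-H gives the C14 allylic alcohol without touching the acetal or the olefin geometry.

**Step 4**
Reactants: 6 (E)-2-(2,2-dimethoxyethyl)penta-2,4-dien-1-ol
Product: 7 tert-butyl{[(2E)-2-(2,2-dimethoxyethyl)penta-2,4-dien-1-yl]oxy}dimethylsilane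
Conditions: TBSCl, imidazole, CH2Cl2, rt
Reagents that add atoms: tert-butyldimethylsilyl chloride CC(C)(C)[Si](C)(C)Cl
Why: Standard silylation of a primary alcohol protects C14–OH until the last step.

**Step 5**
Reactants: 8 but-2-yne-1,4-diol
Product: 9 4-{[tert-butyl(dimethyl)silyl]oxy}but-2-yn-1-ol
Conditions: NaH (1 equiv), THF, 0 °C; then TBSCl (1 equiv)
Reagents that add atoms: tert-butyldimethylsilyl chloride CC(C)(C)[Si](C)(C)Cl
Why: Monodeprotonation of the symmetrical diol gives a poorly soluble monoalkoxide that is silylated once (monoprotection of a symmetrical diol); no stereocentre is involved.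

**Step 6**
Reactants: 9 4-{[tert-butyl(dimethyl)silyl]oxy}but-2-yn-1-ol
Product: 11 (Z)-4-{[tert-butyl(dimethyl)silyl]oxy}-3-iodobut-2-en-1-ol, via cyclic alkenylalanate 10 (not isolated)
Conditions: Red-Al, THF, 0 °C; then I2, −78 °C
Reagents that add atoms: iodine II
Why: Alkoxide-directed trans-hydroalumination delivers hydride to C5 and aluminium to C4 (cis to C6 in a five-membered alanate), and iododealumination with retention gives the iodide cis to C6, fixing the C4=C5 geometry.

**Step 7**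
Reactants: 7 tert-butyl{[(2E)-2-(2,2-dimethoxyethyl)penta-2,4-dien-1-yl]oxy}dimethylsilane; 11 (Z)-4-{[tert-butyl(dimethyl)silyl]oxy}-3-iodobut-2-en-1-ol
Product: 13 (2E,6E)-3,7-bis({[tert-butyl(dimethyl)silyl]oxy}methyl)-9,9-dimethoxynona-2,6-dien-1-ol, via B-alkyl-9-BBN borane 12 (not isolated)
Conditions: 9-BBN, THF, 0 °C → rt; then 11, PdCl2(dppf) (cat.), Ph3As, Cs2CO3, DMF/H2O, rt
Reagents that add atoms: none
Why: Anti-Markovnikov hydroboration of the terminal vinyl group (the trisubstituted olefin is inert to 9-BBN) followed by B-alkyl Suzuki–Miyaura coupling forms C3–C4 with retention at the vinyl iodide, so C3 ends cis to C6.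

**Step 8**
Reactants: 13 (2E,6E)-3,7-bis({[tert-butyl(dimethyl)silyl]oxy}methyl)-9,9-dimethoxynona-2,6-dien-1-ol
Product: 14 (2E,6E)-3,7-bis({[tert-butyl(dimethyl)silyl]oxy}methyl)-9,9-dimethoxynona-2,6-dienal
Conditions: MnO2, CH2Cl2, rt
Reagents that add atoms: none
Why: Heterogeneous MnO2 oxidises the primary allylic alcohol under neutral conditions, so the C4=C5 geometry and the acetal are expected to survive.

**Step 9**
Reactants: 14 (2E,6E)-3,7-bis({[tert-butyl(dimethyl)silyl]oxy}methyl)-9,9-dimethoxynona-2,6-dienal; 15 1-methoxy-4-[(prop-2-yn-1-yloxy)methyl]benzene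
Product: 17 (4R,5E,9E)-6,10-bis({[tert-butyl(dimethyl)silyl]oxy}methyl)-12,12-dimethoxy-1-[(4-methoxybenzyl)oxy]dodeca-5,9-dien-2-yn-4-ol, via alkynyl(methyl)zinc 16 (not isolated)
Conditions: Me2Zn, ProPhenol ligand (20 mol%, enantiomer giving Si-face addition), Ph3PO, toluene, 4 °C
Reagents that add atoms: none
Why: Zinc–ProPhenol-catalysed enantioselective alkynylation of the enal; the chiral dinuclear zinc catalyst delivers the alkynyl group to the Si face of C6, setting the single reagent-controlled stereocentre (6R).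

**Step 10**
Reactants: 17 (4R,5E,9E)-6,10-bis({[tert-butyl(dimethyl)silyl]oxy}methyl)-12,12-dimethoxy-1-[(4-methoxybenzyl)oxy]dodeca-5,9-dien-2-yn-4-ol
Product: 19 (2Z,4R,5E,9E)-6,10-bis({[tert-butyl(dimethyl)silyl]oxy}methyl)-2-iodo-12,12-dimethoxy-1-[(4-methoxybenzyl)oxy]dodeca-2,5,9-trien-4-ol, via alkoxy-alkenylalanate 18 (not isolated)
Conditions: Red-Al, THF, −20 → 0 °C; then I2, −78 °C
Reagents that add atoms: iodine II
Why: Only the free C6 alkoxide can direct trans-hydroalumination, so hydride goes to C7 and aluminium to C11 cis to C6; iodination with retention gives the Z-iodide needed for lactone closure, and the low temperature should prevent elimination of the PMB-oxy group.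

**Step 11**
Reactants: 19 (2Z,4R,5E,9E)-6,10-bis({[tert-butyl(dimethyl)silyl]oxy}methyl)-2-iodo-12,12-dimethoxy-1-[(4-methoxybenzyl)oxy]dodeca-2,5,9-trien-4-ol
Product: 20 (5R)-5-[(1E,5E)-2,6-bis({[tert-butyl(dimethyl)silyl]oxy}methyl)-8,8-dimethoxyocta-1,5-dien-1-yl]-3-{[(4-methoxybenzyl)oxy]methyl}furan-2(5H)-one
Conditions: PdCl2(PPh3)2 (cat.), CO (1 atm), K2CO3, THF, rt
Reagents that add atoms: carbon monoxide [C-]#[O+]
Why: Palladium-catalysed carbonylative lactonisation: oxidative addition into C11–I, CO insertion and capture of the acylpalladium by the cis C6 hydroxyl close the butenolide and bring in C12 without touching C6.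

**Step 12**
Reactants: 20 (5R)-5-[(1E,5E)-2,6-bis({[tert-butyl(dimethyl)silyl]oxy}methyl)-8,8-dimethoxyocta-1,5-dien-1-yl]-3-{[(4-methoxybenzyl)oxy]methyl}furan-2(5H)-one
Product: 21 (5R)-5-[(1E,5E)-2,6-bis({[tert-butyl(dimethyl)silyl]oxy}methyl)-8,8-dimethoxyocta-1,5-dien-1-yl]-3-(hydroxymethyl)furan-2(5H)-one
Conditions: DDQ, CH2Cl2/pH 7 buffer, 0 °C
Reagents that add atoms: none
Why: Oxidative PMB cleavage by DDQ under buffered conditions should leave the TBS ethers, the acetal and the olefins untouched.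

**Step 13**
Reactants: 21 (5R)-5-[(1E,5E)-2,6-bis({[tert-butyl(dimethyl)silyl]oxy}methyl)-8,8-dimethoxyocta-1,5-dien-1-yl]-3-(hydroxymethyl)furan-2(5H)-one
Product: 22 (5R)-3-(bromomethyl)-5-[(1E,5E)-2,6-bis({[tert-butyl(dimethyl)silyl]oxy}methyl)-8,8-dimethoxyocta-1,5-dien-1-yl]furan-2(5H)-one
Conditions: CBr4, PPh3, CH2Cl2, −20 → 0 °C
Reagents that add atoms: carbon tetrabromide BrC(Br)(Br)Br
Why: Appel bromination displaces the alkoxyphosphonium at primary allylic C13 by bromide under neutral conditions, giving the conjugated allylic bromide.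

**Step 14**
Reactants: 22 (5R)-3-(bromomethyl)-5-[(1E,5E)-2,6-bis({[tert-butyl(dimethyl)silyl]oxy}methyl)-8,8-dimethoxyocta-1,5-dien-1-yl]furan-2(5H)-one
Product: 23 (5R)-3-(bromomethyl)-5-[(1E,5E)-2,6-bis({[tert-butyl(dimethyl)silyl]oxy}methyl)-8-oxoocta-1,5-dien-1-yl]furan-2(5H)-one
Conditions: SiO2, 10% aq. oxalic acid, CH2Cl2, rt
Reagents that add atoms: water O
Why: Mild acid-catalysed acetal hydrolysis on wet silica gel should release the β,γ-unsaturated C8 aldehyde without cleaving the TBS ethers or moving the C1=C10 bond into conjugation.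

**Step 15**
Reactants: 23 (5R)-3-(bromomethyl)-5-[(1E,5E)-2,6-bis({[tert-butyl(dimethyl)silyl]oxy}methyl)-8-oxoocta-1,5-dien-1-yl]furan-2(5H)-one
Product: 25 (6R,7R,8S)-14,15-bis{[tert-butyl(dimethyl)silyl]oxy}-8-hydroxy-cis,cis-germacra-1(10),4,11(13)-trien-12,6-olide (8α-OH; trans-fused lactone), via allylchromium(III) dichloride 24 (not isolated)
Conditions: CrCl2 (10 equiv), THF, rt; 23 added by syringe pump (final about 2 mM); aq. NH4Cl work-up
Reagents that add atoms: none
Why: CrCl2 reduces the allylic C13–Br bond to the allylchromium(III) species 24, whose γ-terminus C7 adds to the tethered C8 aldehyde through a six-membered Zimmerman–Traxler transition state (chromium on C13 bound to O8), so that C7–C8 forms with allyl transposition and the C11=C13 exo-methylene appears; the closest known reactions are the intramolecular Nozaki–Hiyama allylations of 2-(bromomethyl)acrylate-type bromides that close ten-membered germacranolide rings and the Barbier allylations of 3-(bromomethyl)furan-2(5H)-one. The ten-membered carbocycle closes in the 10-exo-trig mode at the C8 carbonyl, the nucleophile reacting in the SE2′ sense at C7 of the butenolide. C7 is controlled by C6: A(1,3) strain between C3H2 and the C6 substituents across the ring-cis C4=C5 olefin keeps H6 in the olefin plane, so the tether leaves over the H6 face and delivers C8 to the face of C7 anti to C5, giving the trans-fused lactone (7R). C8 is controlled by the chair: the butenolide fixes the allyl unit with C6 trans to C13, C9 sits equatorial to avoid the 1,3-diaxial clash with the lactone carbonyl C12, and the anti adduct 8S (8α-OH) should result. The step needs γ- over α-attack (α-attack would need a twelve-membered ring and has no cyclic transition state), cyclisation over oligomerisation (slow addition, high dilution) and survival of the β,γ-unsaturated aldehyde (neutral chromium(II) conditions).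

**Step 16**
Reactants: 25 (6R,7R,8S)-14,15-bis{[tert-butyl(dimethyl)silyl]oxy}-8-hydroxy-cis,cis-germacra-1(10),4,11(13)-trien-12,6-olide; 26 3-methylbutanoic acid (isovaleric acid)
Product: 27 (6R,7R,8R)-14,15-bis{[tert-butyl(dimethyl)silyl]oxy}-8-(3-methylbutanoyloxy)-cis,cis-germacra-1(10),4,11(13)-trien-12,6-olide
Conditions: PPh3/DIAD (premixed), toluene, 0 °C → rt
Reagents that add atoms: none
Why: Mitsunobu esterification: isovalerate displaces the C8 oxyphosphonium by SN2 with inversion (8S → 8R), so the ester is installed and C8 is brought to the 8β configuration in one operation.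

**Step 17**
Reactants: 27 (6R,7R,8R)-14,15-bis{[tert-butyl(dimethyl)silyl]oxy}-8-(3-methylbutanoyloxy)-cis,cis-germacra-1(10),4,11(13)-trien-12,6-olide
Product: 28 CNP0199826.1, (6R,7R,8R)-14,15-dihydroxy-8-(3-methylbutanoyloxy)-cis,cis-germacra-1(10),4,11(13)-trien-12,6-olide
Conditions: HF·pyridine, pyridine/THF, 0 °C → rt
Reagents that add atoms: none
Why: Buffered fluoride cleavage of the two primary TBS ethers should leave the isovalerate, the lactone and its exo-methylene untouched.

**Compound list**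

1 | triethyl phosphonoacetate | CCOC(=O)CP(=O)(OCC)OCC | starting material
2 | 2-bromo-1,1-dimethoxyethane | COC(CBr)OC | starting material
3 | ethyl 2-(diethoxyphosphoryl)-4,4-dimethoxybutanoate (racemic) | CCOC(=O)C(CC(OC)OC)P(=O)(OCC)OCC | intermediate
4 | acrolein | C=CC=O | starting material
5 | ethyl (E)-2-(2,2-dimethoxyethyl)penta-2,4-dienoate | C=C/C=C(/C(=O)OCC)CC(OC)OC | intermediate
6 | (E)-2-(2,2-dimethoxyethyl)penta-2,4-dien-1-ol | C=C/C=C(/CO)CC(OC)OC | intermediate
7 | tert-butyl{[(2E)-2-(2,2-dimethoxyethyl)penta-2,4-dien-1-yl]oxy}dimethylsilane | C=C/C=C(/CO[Si](C)(C)C(C)(C)C)CC(OC)OC | intermediate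
8 | but-2-yne-1,4-diol | OCC#CCO | starting material
9 | 4-{[tert-butyl(dimethyl)silyl]oxy}but-2-yn-1-ol | OCC#CCO[Si](C)(C)C(C)(C)C | intermediate
10 | sodium cyclic alkenylalanate from 9 (five-membered O–Al–C ring, two 2-methoxyethoxy ligands; not isolated) | [Na+].COCCO[Al-]1(OCCOC)OCC=C1CO[Si](C)(C)C(C)(C)C | intermediate
11 | (Z)-4-{[tert-butyl(dimethyl)silyl]oxy}-3-iodobut-2-en-1-ol | OC/C=C(/CO[Si](C)(C)C(C)(C)C)I | intermediate
12 | 9-[(3E)-4-({[tert-butyl(dimethyl)silyl]oxy}methyl)-6,6-dimethoxyhex-3-en-1-yl]-9-borabicyclo[3.3.1]nonane (not isolated) | B1(CC/C=C(/CO[Si](C)(C)C(C)(C)C)CC(OC)OC)C2CCCC1CCC2 | intermediate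
13 | (2E,6E)-3,7-bis({[tert-butyl(dimethyl)silyl]oxy}methyl)-9,9-dimethoxynona-2,6-dien-1-ol | OC/C=C(/CO[Si](C)(C)C(C)(C)C)CC/C=C(/CO[Si](C)(C)C(C)(C)C)CC(OC)OC | intermediate
14 | (2E,6E)-3,7-bis({[tert-butyl(dimethyl)silyl]oxy}methyl)-9,9-dimethoxynona-2,6-dienal | O=C/C=C(/CO[Si](C)(C)C(C)(C)C)CC/C=C(/CO[Si](C)(C)C(C)(C)C)CC(OC)OC | intermediate
15 | 1-methoxy-4-[(prop-2-yn-1-yloxy)methyl]benzene (PMB propargyl ether) | C#CCOCc1ccc(OC)cc1 | starting material
16 | {3-[(4-methoxybenzyl)oxy]prop-1-yn-1-yl}(methyl)zinc (not isolated) | C[Zn]C#CCOCc1ccc(OC)cc1 | intermediate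
17 | (4R,5E,9E)-6,10-bis({[tert-butyl(dimethyl)silyl]oxy}methyl)-12,12-dimethoxy-1-[(4-methoxybenzyl)oxy]dodeca-5,9-dien-2-yn-4-ol | O[C@@H](C#CCOCc1ccc(OC)cc1)/C=C(/CO[Si](C)(C)C(C)(C)C)CC/C=C(/CO[Si](C)(C)C(C)(C)C)CC(OC)OC | intermediate
18 | sodium cyclic alkoxy-alkenylalanate from 17 (Al on C11, O6 bound to Al; not isolated) | [Na+].COCCO[Al-]1(OCCOC)O[C@@H](C=C1COCc2ccc(OC)cc2)/C=C(/CO[Si](C)(C)C(C)(C)C)CC/C=C(/CO[Si](C)(C)C(C)(C)C)CC(OC)OC | intermediate
19 | (2Z,4R,5E,9E)-6,10-bis({[tert-butyl(dimethyl)silyl]oxy}methyl)-2-iodo-12,12-dimethoxy-1-[(4-methoxybenzyl)oxy]dodeca-2,5,9-trien-4-ol | O[C@@H](/C=C(/COCc1ccc(OC)cc1)I)/C=C(/CO[Si](C)(C)C(C)(C)C)CC/C=C(/CO[Si](C)(C)C(C)(C)C)CC(OC)OC | intermediate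
20 | (5R)-5-[(1E,5E)-2,6-bis({[tert-butyl(dimethyl)silyl]oxy}methyl)-8,8-dimethoxyocta-1,5-dien-1-yl]-3-{[(4-methoxybenzyl)oxy]methyl}furan-2(5H)-one | O=C1O[C@@H](C=C1COCc2ccc(OC)cc2)/C=C(/CO[Si](C)(C)C(C)(C)C)CC/C=C(/CO[Si](C)(C)C(C)(C)C)CC(OC)OC | intermediate
21 | (5R)-5-[(1E,5E)-2,6-bis({[tert-butyl(dimethyl)silyl]oxy}methyl)-8,8-dimethoxyocta-1,5-dien-1-yl]-3-(hydroxymethyl)furan-2(5H)-one | O=C1O[C@@H](C=C1CO)/C=C(/CO[Si](C)(C)C(C)(C)C)CC/C=C(/CO[Si](C)(C)C(C)(C)C)CC(OC)OC | intermediate
22 | (5R)-3-(bromomethyl)-5-[(1E,5E)-2,6-bis({[tert-butyl(dimethyl)silyl]oxy}methyl)-8,8-dimethoxyocta-1,5-dien-1-yl]furan-2(5H)-one | O=C1O[C@@H](C=C1CBr)/C=C(/CO[Si](C)(C)C(C)(C)C)CC/C=C(/CO[Si](C)(C)C(C)(C)C)CC(OC)OC | intermediate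
23 | (5R)-3-(bromomethyl)-5-[(1E,5E)-2,6-bis({[tert-butyl(dimethyl)silyl]oxy}methyl)-8-oxoocta-1,5-dien-1-yl]furan-2(5H)-one | O=C1O[C@@H](C=C1CBr)/C=C(/CO[Si](C)(C)C(C)(C)C)CC/C=C(/CO[Si](C)(C)C(C)(C)C)CC=O | intermediate
24 | allylchromium(III) dichloride from 23 (Cr on C13; not isolated) | O=C1O[C@@H](C=C1C[Cr](Cl)Cl)/C=C(/CO[Si](C)(C)C(C)(C)C)CC/C=C(/CO[Si](C)(C)C(C)(C)C)CC=O | intermediate
25 | (6R,7R,8S)-14,15-bis{[tert-butyl(dimethyl)silyl]oxy}-8-hydroxy-cis,cis-germacra-1(10),4,11(13)-trien-12,6-olide (8α-OH) | C=C1C(=O)O[C@@H]2/C=C(/CO[Si](C)(C)C(C)(C)C)CC/C=C(/CO[Si](C)(C)C(C)(C)C)C[C@H](O)[C@@H]12 | intermediate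
26 | 3-methylbutanoic acid (isovaleric acid) | CC(C)CC(=O)O | starting material
27 | (6R,7R,8R)-14,15-bis{[tert-butyl(dimethyl)silyl]oxy}-8-(3-methylbutanoyloxy)-cis,cis-germacra-1(10),4,11(13)-trien-12,6-olide | C=C1C(=O)O[C@@H]2/C=C(/CO[Si](C)(C)C(C)(C)C)CC/C=C(/CO[Si](C)(C)C(C)(C)C)C[C@@H](OC(=O)CC(C)C)[C@@H]12 | intermediate
28 | CNP0199826.1, (6R,7R,8R)-14,15-dihydroxy-8-(3-methylbutanoyloxy)-cis,cis-germacra-1(10),4,11(13)-trien-12,6-olide | C=C1C(=O)O[C@@H]2/C=C(/CO)CC/C=C(/CO)C[C@@H](OC(=O)CC(C)C)[C@@H]12 | target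

**Step count.** Total: 17 steps. Longest linear sequence: 15 steps (steps 1–4 and 7–17; steps 5–6 make the second fragment).

**Steps most likely to fail**

Step 15 (ring closure). Intermolecular allylation (oligomerisation) may outrun the ten-membered closure, the aldehyde may be delivered to the C5 face of C7 (cis-fused lactone), or the allylchromium may simply be protonated.

Step 16 (Mitsunobu). The activated C8 oxyphosphonium may eliminate towards C9 (diene with C1=C10) or C7 instead of being substituted, or substitution at the hindered carbinol may stall. The fallback replaces inversion by an oxidation–reduction sequence. It sets out from 25: Dess–Martin periodinane (NaHCO3, CH2Cl2) should give the C8 ketone F1; Luche reduction (NaBH4, CeCl3, MeOH, −78 °C), with hydride arriving from the exposed outer face, should give the 8β-alcohol F2; acylation with isovaleric anhydride and DMAP in pyridine comes back to the route at 27.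

Step 11 (carbonylative lactonisation). The carbonate base may enolise the γ-alkenyl butenolide at C6 and erode its configuration, and Pd(0) may ionise the allylic C6–O bond of the product. The fallback avoids palladium and base altogether. It sets out from 17: the alanate 18 formed with Red-Al is quenched with CO2 instead of iodine (carboxylation of the alkenyl–aluminium bond with retention), which after mild acidification should give the (Z)-hydroxy acid F3. F3 lactonises spontaneously and comes back to the route at 20.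

**Further compounds**

F1 | step 16 | (6R,7S)-14,15-bis{[tert-butyl(dimethyl)silyl]oxy}-8-oxo-cis,cis-germacra-1(10),4,11(13)-trien-12,6-olide | C=C1C(=O)O[C@@H]2/C=C(/CO[Si](C)(C)C(C)(C)C)CC/C=C(/CO[Si](C)(C)C(C)(C)C)CC(=O)[C@@H]12
F2 | step 16 | (6R,7R,8R)-14,15-bis{[tert-butyl(dimethyl)silyl]oxy}-8-hydroxy-cis,cis-germacra-1(10),4,11(13)-trien-12,6-olide (8β-OH) | C=C1C(=O)O[C@@H]2/C=C(/CO[Si](C)(C)C(C)(C)C)CC/C=C(/CO[Si](C)(C)C(C)(C)C)C[C@@H](O)[C@@H]12
F3 | step 11 | (2Z,4R,5E,9E)-6,10-bis({[tert-butyl(dimethyl)silyl]oxy}methyl)-4-hydroxy-12,12-dimethoxy-2-{[(4-methoxybenzyl)oxy]methyl}dodeca-2,5,9-trienoic acid | O[C@@H](/C=C(/COCc1ccc(OC)cc1)C(=O)O)/C=C(/CO[Si](C)(C)C(C)(C)C)CC/C=C(/CO[Si](C)(C)C(C)(C)C)CC(OC)OC
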